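## The problem

The target 36 is a linear chain of ten benzene rings, A to J, joined by nine diaryl ether oxygens and carrying twenty-six free hydroxyl groups; it has no stereocentre, so the task is one of regiochemistry, hindered C–O bond formation and handling. Ring A is a phloroglucinol whose C2, the carbon between two hydroxyl carbons, carries the oxygen to ring B; rings B, D, F and H are 2,6-dihydroxy-1,4-phenylenedioxy units, rings C, E, G and I are 3,4,5-trihydroxy-1,2-phenylenedioxy units, and ring J is a 3,4,5-trihydroxyphenyl end group. Every ether oxygen is bonded on one side to an aryl carbon flanked by two oxygenated carbons, so each coupling must use the crowded ring as the nucleophile (a 2,6-dioxygenated phenol) and the other ring as the electrophile, at a carbon with at most one ortho substituent. The free pyrogallol and phloroglucinol rings are oxidised by air, most readily in base, and are attacked by electrophiles; all hydroxyls therefore stay masked until the last step, which must be non-oxidative. One robust mask, methyl, is enough, since nothing has to be told apart at the end. The pair B–C recurs as D–E, F–G and H–I, so one two-ring building block can be used three times. The key step rests on ring A: its oxygenated carbons C1, C3 and C5 alternate with C2 (aryloxy), C4 and C6 (hydrogen), the pattern of a folded 3,5-dioxoheptanedioate chain whose central carbon, between two ketones, bears the aryloxy group and whose C6 can be joined to the C1 ester carbon.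

## Retrosynthesis

**36 from 35.** The twenty-six O–CH3 bonds are cut last. The precursor is the hexacosamethyl ether 35. Methyl is preferred to benzyl because every ring except A derives from a purchasable methyl ether (1, 16, 20, 34), and because methyl ethers survive base, peracid, copper and hydrogenolysis. The forward step needs a reagent that cleaves aryl methyl ethers but not diaryl ethers.

**35 from 33 and 34.** The I–J ether is cut between the oxygen on ring I C2 and ring J C1. This leaves the crowded nonamer phenol 33 and the unhindered, purchasable bromide 34. The opposite polarity would need a halide between two oxygenated carbons on ring I. The forward reaction is a copper-catalysed coupling of a 2,6-dioxygenated phenol.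

**33 from 24 and three units of 21.** The C–D, E–F and G–H ethers are cut in the same sense (ring C, E or G C2–O as phenol; ring D, F or H C1 as bromide). Each cut removes the same two-ring block 21, whose formyl group is a latent hydroxyl for the next round. The intermediates are aldehydes 25, 28 and 31 and phenols 27, 30 and 33. Against adding single rings this halves the number of operations on the growing chain. The forward cycle is an Ullmann coupling that tolerates an aldehyde, then a Baeyer–Villiger oxidation.

**24 from 15 and 19; 21 from 20 and 19.** The B–C-type ether is cut at ring C C1. The phenol between two methoxy groups (15 or 20) is the nucleophile, and fluoroaldehyde 19 is the electrophile. Its formyl group activates the ortho fluoride and afterwards becomes the C2 hydroxyl (22 to 24). Because this bond is made without metal, the bromide of 20 survives into 21. A copper coupling at this bond would not allow that.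

**19 from 18 from 16.** The formyl C–C bond is cut first. The two free positions of 18 are equivalent, so formylation can give only 19. The C–F bond is traced to the amine of purchasable 16.

**15 from 14, 13 and 11.** No skeletal bond is cut here. The benzyl group of 14 is the one mask that can be removed beside methyl ethers. The methyl ethers of 14 come from triol 13, and 13 from ester 11 by loss of the carboxyl carbon. That carbon was needed only to make the ring closure possible.

**11 from 10 (key disconnection).** The C6–C1 bond of ring A (chain numbering) is cut, opening the ring to the symmetric triketo diester 10. A copper coupling at ring A C2 would also make the A–B ether. The Claisen route forms it earlier, as a simple alkyl aryl ether, and then builds ring A around it, so the aryloxy group lands between two hydroxyl carbons by construction. The precursor is acyclic and symmetric, so either arm can close. The forward reaction must favour C- over O-acylation.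

**10 from 8 and 9; 8 from 6; 6 from 4 and 5; 4 from 2 from 1.** The C4–C5 bond of 10 is cut to the bis-silyl dienol ether 8 and methyl malonyl chloride 9. A neutral acylation is chosen because the acidic methylene of 9 would quench a dianion. Diene 8 comes from β-keto ester 6 through silyl enol ether 7. The ether bond of 6 is an SN2 displacement on chloroketone 5 by phenol 4. Phenol 4 comes from syringaldehyde 1 by benzylation (2) and Baeyer–Villiger oxidation.

## Roads not taken

Alternative 1: Here eighteen hydroxyls on rings A to I, each ortho or para to an ether-bearing carbon, are traced back to formyl groups. The octadecaformyl decamer A2 would be assembled by SNAr reactions of phenoxides with fluoroarenes activated by those formyl groups. One eighteen-fold Baeyer–Villiger oxidation with methanolysis of the formates would then give the octamethyl ether A1, and cleavage of eight methyl ethers would finish.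

- Merits: every ether bond forms under double carbonyl activation, without metal, even at the crowded carbons. The formyl groups serve twice. On paper the route is shorter and more convergent than the chosen one.
- Weak points: the rings of A2 each carry two formyl groups and are electron-poor, where hydride migration to carboxylic acids competes with aryl migration. As oxidation proceeds, free electron-rich phenols face the peracid and can go on to quinones. Eighteen sites must all react correctly in one flask; any shortfall gives congeners that differ by one group in a molecule of this size. A1, with eighteen free hydroxyls, is nearly as fragile as 36 and still needs a demethylation.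
- Comparison: in step count and in the ease of each C–O bond formation this road is better. The chosen plan borrows the same formyl tactic but applies it one aldehyde at a time on electron-rich rings, so each oxidation gives a single purifiable phenol and no free polyphenol exists before the last step.

Alternative 2: Ring D is cut across two C–C bonds. Cyclobutenone A4 would be heated with (triisopropylsilyloxy)acetylene A5. The derived vinylketene and the alkyne combine by (2+2) addition, ring opening and 6π closure to give the D–E phenol A3.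

- Merits: the pericyclic cascade fixes the regiochemistry, and ring D arrives with three differentiated oxygens around the aryloxy carbon.
- Weak points: the differentiation is not needed, since both ring D hydroxyls are free in 36. The oxygen that must bond to ring C is the silyl ether and the free hydroxyl is the wrong one, so protecting groups must be shuffled. The bromide of A3 sits on ring E C2 between two oxygenated carbons, the worst electrophile for the next ether coupling. A4 and A5 are specialised, sensitive reagents, and the sequence builds only one of four such rings.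
- Comparison: both plans build one ring from acyclic or small-ring precursors. This road would be better if partially protected congeners were wanted. The chosen plan builds the terminal ring A from a cheap triketide and buys the B-type rings ready-made.

Alternative 3: Ring C is cut at its C1–C2 bond. Cyclobutenone A7 would be thermolysed to a dienylketene whose 6π electrocyclisation and tautomerisation give trimer phenol A6, which is the same compound as 24 of the chosen route.

- Merits: the free hydroxyl appears exactly at ring C C2 with no peracid, the three methoxy groups come from the four-membered ring, and no SNAr on a weakly activated fluoride is needed.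
- Weak points: A7 requires a (Z)-2-aryloxyvinyl metal reagent derived from phenol 15, and such a reagent can lose aryloxide by β-elimination. It also requires O-methylation of a tertiary alkoxide and a thermolysis. Phenol 15 must still be made. The sequence serves one of four pentaoxygenated rings unless repeated.
- Comparison: for the single step from ring B to ring C this road is about as short and avoids the two points at which the chosen route is exposed (SNAr reactivity, peracid selectivity). Against that, the chosen plan uses one simple reagent, 19, for all four such rings and needs no organometallic step.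

Key step: step 6

## Route

Remark on the chemistry: 36 has no stereocentre. The enol ether double bonds of 7 and 8 are expected as mixtures of geometric isomers, which does not matter because both are consumed in step 5. Compound 10 is drawn as its triketo tautomer.

Step 1
Reactants: 1 syringaldehyde
Product: 2 4-(benzyloxy)-3,5-dimethoxybenzaldehyde
Conditions: BnBr, K2CO3, DMF, 60 °C
Reagents that add atoms: benzyl bromide, BrCc1ccccc1
Why: Williamson benzylation of the acidic syringyl phenol; benzyl is the one group on ring B that can later be removed beside methyl ethers.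

Step 2
Reactants: 2 4-(benzyloxy)-3,5-dimethoxybenzaldehyde
Product: 4 4-(benzyloxy)-3,5-dimethoxyphenol, via aryl formate 3 (not isolated)
Conditions: mCPBA, CH2Cl2, 0 °C to rt; then K2CO3 (cat.), MeOH, rt
Reagents that add atoms: 3-chloroperbenzoic acid, OOC(=O)c1cccc(Cl)c1
Why: Baeyer–Villiger (Dakin-type) oxidation of an electron-rich benzaldehyde; the para-alkoxyaryl group migrates in preference to hydride, and methanolysis of the formate frees the phenol.

Step 3
Reactants: 4 4-(benzyloxy)-3,5-dimethoxyphenol; 5 methyl 4-chloro-3-oxobutanoate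
Product: 6 methyl 4-[4-(benzyloxy)-3,5-dimethoxyphenoxy]-3-oxobutanoate
Conditions: NaH (2.2 equiv), THF, 0 °C to rt; aq. NH4Cl
Reagents that add atoms: none
Why: Williamson ether synthesis on an α-chloroketone; the second equivalent of NaH holds 5 as its enolate, which protects the ketone and C2, while the unhindered phenoxide of 4 displaces the primary chloride (SN2). This makes the future A–B ether bond as a simple alkyl aryl ether.

Step 4
Reactants: 6 methyl 4-[4-(benzyloxy)-3,5-dimethoxyphenoxy]-3-oxobutanoate
Product: 8 4-[4-(benzyloxy)-3,5-dimethoxyphenoxy]-1-methoxy-1,3-bis(trimethylsilyloxy)buta-1,3-diene, via silyl enol ether 7 (not isolated)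
Conditions: TMSCl, Et3N, toluene, rt; filter, concentrate; then LiN(iPr)2, THF, −78 °C; TMSCl, −78 to 0 °C
Reagents that add atoms: chlorotrimethylsilane, C[Si](C)(C)Cl
Why: Standard two-stage bis-silylation of a β-keto ester: O-silylation of the enol, then γ-deprotonation and O-silylation of the ester dienolate. The product is a neutral equivalent of the β-keto ester dianion and is used crude.

Step 5
Reactants: 8 4-[4-(benzyloxy)-3,5-dimethoxyphenoxy]-1-methoxy-1,3-bis(trimethylsilyloxy)buta-1,3-diene; 9 methyl 3-chloro-3-oxopropanoate (methyl malonyl chloride)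
Product: 10 dimethyl 4-[4-(benzyloxy)-3,5-dimethoxyphenoxy]-3,5-dioxoheptanedioate
Conditions: CH2Cl2, −78 °C to rt; aq. NH4Cl
Reagents that add atoms: none
Why: Mukaiyama-type C-acylation of a 1,3-bis(silyloxy)diene at its terminal carbon by an acid chloride, the known access to 3,5-dioxo esters. No base is present, so the acidic methylene of 9 is not deprotonated, and the new C4–C5 bond forms at the aryloxy-bearing carbon.

Step 6
Reactants: 10 dimethyl 4-[4-(benzyloxy)-3,5-dimethoxyphenoxy]-3,5-dioxoheptanedioate
Product: 11 methyl 3-[4-(benzyloxy)-3,5-dimethoxyphenoxy]-2,4,6-trihydroxybenzoate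
Conditions: Mg(OMe)2 (3 equiv), MeOH, reflux; then 1 M HCl
Reagents that add atoms: none
Why: Mg(OMe)2 first forms the magnesium chelate of the C3/C5 diketone enolate (C4–H is the most acidic proton), which folds the chain and shields both ketones from retro-Claisen attack; a second deprotonation at C6, made possible by the C7 ester, gives an ester enolate. C6 adds to the C1 ester carbonyl in a 6-exo-trig closure (the ester enolate double bond lies outside the new ring), methoxide leaves, and the resulting 2,4,6-trioxocyclohexanecarboxylate enolises at once to the aromatic triol, held as its magnesium salicylate chelate. The closest known reaction type is the base-mediated Claisen (Dieckmann-type) cyclisation of 3,5-dioxoheptanedioates and related β-polyketo esters to phloroglucinol carboxylates, the laboratory counterpart of polyketide aromatisation. No stereocentre is formed, and because 10 is symmetric about C4 either arm can act as the nucleophile with the same result, so there is no regiochemical question. The selectivity needed is carbon over oxygen acylation: attack by the C5 enol oxygen would give a 4-hydroxy-2-pyranone, but methoxide reopens that lactone under the conditions, whereas aromatisation and phenoxide formation are irreversible, so the mixture should drain to 11. Magnesium chelation and the soft, doubly stabilised C6 nucleophile both favour the carbon pathway. The aryloxy group at C4 ends between two hydroxyl-bearing carbons without any coupling at a crowded aryl carbon, and the benzyl ether and ring B are inert to methoxide.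

Step 7
Reactants: 11 methyl 3-[4-(benzyloxy)-3,5-dimethoxyphenoxy]-2,4,6-trihydroxybenzoate
Product: 13 2-[4-(benzyloxy)-3,5-dimethoxyphenoxy]benzene-1,3,5-triol, via carboxylic acid 12 (not isolated)
Conditions: 2 M NaOH (degassed), 80 °C, argon; then 2 M HCl, 60 °C
Reagents that add atoms: none
Why: Saponification followed by protodecarboxylation; 2,4,6-trihydroxybenzoic acids lose CO2 readily through ipso-protonation of the electron-rich ring. Oxygen is excluded because the phloroglucinol anion is air-sensitive.

Step 8
Reactants: 13 2-[4-(benzyloxy)-3,5-dimethoxyphenoxy]benzene-1,3,5-triol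
Product: 14 2-[4-(benzyloxy)-3,5-dimethoxyphenoxy]-1,3,5-trimethoxybenzene
Conditions: Me2SO4, K2CO3, acetone, reflux
Reagents that add atoms: dimethyl sulfate, COS(=O)(=O)OC
Why: Exhaustive O-methylation of a phloroglucinol with a hard alkylating agent and carbonate in acetone, conditions that favour O- over C-alkylation.

Step 9
Reactants: 14 2-[4-(benzyloxy)-3,5-dimethoxyphenoxy]-1,3,5-trimethoxybenzene
Product: 15 2,6-dimethoxy-4-(2,4,6-trimethoxyphenoxy)phenol (phenol A–B)
Conditions: H2 (1 atm), 10% Pd/C, EtOAc–MeOH, rt
Reagents that add atoms: none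
Why: Hydrogenolysis of the benzyl ether; methyl and diaryl ethers are inert, and the ring B hydroxyl between two methoxy groups is revealed.

Step 10
Reactants: 16 3,4,5-trimethoxyaniline
Product: 18 5-fluoro-1,2,3-trimethoxybenzene, via diazonium tetrafluoroborate 17 (not isolated)
Conditions: NOBF4, CH2Cl2, 0 °C; then 1,2-dichlorobenzene, 110 °C
Reagents that add atoms: nitrosonium tetrafluoroborate, N#[O+].F[B-](F)(F)F
Why: Balz–Schiemann reaction: diazotisation gives the diazonium tetrafluoroborate, whose thermolysis delivers the aryl fluoride with loss of N2 and BF3.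

Step 11
Reactants: 18 5-fluoro-1,2,3-trimethoxybenzene
Product: 19 6-fluoro-2,3,4-trimethoxybenzaldehyde
Conditions: Cl2CHOMe, TiCl4, CH2Cl2, −10 to 0 °C; then ice-water
Reagents that add atoms: dichloromethyl methyl ether, COC(Cl)Cl; water, O
Why: Rieche formylation; the two free positions of 18 are equivalent and each is activated by an ortho and a para methoxy group, so only one aldehyde can form. Low temperature limits Lewis-acid demethylation.

Step 12
Reactants: 19 6-fluoro-2,3,4-trimethoxybenzaldehyde; 20 4-bromo-2,6-dimethoxyphenol
Product: 21 6-(4-bromo-2,6-dimethoxyphenoxy)-2,3,4-trimethoxybenzaldehyde (two-ring block)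
Conditions: K2CO3, DMF, 120 °C, argon
Reagents that add atoms: none
Why: SNAr: the fluoride ortho to the formyl group is displaced by the phenoxide through a Meisenheimer adduct stabilised by the aldehyde. The aryl bromide is untouched because no metal is present.

Step 13
Reactants: 15 2,6-dimethoxy-4-(2,4,6-trimethoxyphenoxy)phenol; 19 6-fluoro-2,3,4-trimethoxybenzaldehyde
Product: 22 6-[2,6-dimethoxy-4-(2,4,6-trimethoxyphenoxy)phenoxy]-2,3,4-trimethoxybenzaldehyde (trimer aldehyde A–C)
Conditions: K2CO3, DMF, 120 °C, argon
Reagents that add atoms: none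
Why: The same SNAr as in step 12; the crowded ring B phenoxide is the nucleophile and the carbon attacked on ring C has only one ortho substituent.

Step 14
Reactants: 22 trimer aldehyde A–C
Product: 24 6-[2,6-dimethoxy-4-(2,4,6-trimethoxyphenoxy)phenoxy]-2,3,4-trimethoxyphenol (trimer phenol A–C), via trimer formate 23 (not isolated)
Conditions: mCPBA, CH2Cl2, 0 °C to rt; then K2CO3 (cat.), MeOH, rt
Reagents that add atoms: 3-chloroperbenzoic acid, OOC(=O)c1cccc(Cl)c1
Why: Baeyer–Villiger oxidation; the aryl group, carrying ortho and para oxygen donors, migrates. Methanolysis gives the ring C C2 phenol; a slight excess of peracid at low temperature limits attack on the electron-rich rings.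

Step 15
Reactants: 24 trimer phenol A–C; 21 6-(4-bromo-2,6-dimethoxyphenoxy)-2,3,4-trimethoxybenzaldehyde
Product: 25 pentamer aldehyde A–E (formyl group on ring E C2)
Conditions: CuI (10 mol%), picolinic acid (20 mol%), K3PO4, DMSO, 90 °C
Reagents that add atoms: none
Why: Ullmann-type copper-catalysed diaryl ether synthesis with the picolinic acid ligand system developed for ortho,ortho'-disubstituted phenols. The bromide of 21 is flanked by two hydrogens, and the non-enolisable aldehyde is a spectator.

Step 16
Reactants: 25 pentamer aldehyde A–E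
Product: 27 pentamer phenol A–E (hydroxyl on ring E C2), via pentamer formate 26 (not isolated)
Conditions: mCPBA, CH2Cl2, 0 °C to rt; then K2CO3 (cat.), MeOH, rt
Reagents that add atoms: 3-chloroperbenzoic acid, OOC(=O)c1cccc(Cl)c1
Why: Baeyer–Villiger oxidation and formate methanolysis as in step 14.

Step 17
Reactants: 27 pentamer phenol A–E; 21 6-(4-bromo-2,6-dimethoxyphenoxy)-2,3,4-trimethoxybenzaldehyde
Product: 28 heptamer aldehyde A–G (formyl group on ring G C2)
Conditions: CuI (10 mol%), picolinic acid (20 mol%), K3PO4, DMSO, 90 °C
Reagents that add atoms: none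
Why: Ullmann-type coupling as in step 15; the reacting phenol has the same local environment as 24.

Step 18
Reactants: 28 heptamer aldehyde A–G
Product: 30 heptamer phenol A–G (hydroxyl on ring G C2), via heptamer formate 29 (not isolated)
Conditions: mCPBA, CH2Cl2, 0 °C to rt; then K2CO3 (cat.), MeOH, rt
Reagents that add atoms: 3-chloroperbenzoic acid, OOC(=O)c1cccc(Cl)c1
Why: Baeyer–Villiger oxidation and formate methanolysis as in step 14.

Step 19
Reactants: 30 heptamer phenol A–G; 21 6-(4-bromo-2,6-dimethoxyphenoxy)-2,3,4-trimethoxybenzaldehyde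
Product: 31 nonamer aldehyde A–I (formyl group on ring I C2)
Conditions: CuI (10 mol%), picolinic acid (20 mol%), K3PO4, DMSO, 90 °C
Reagents that add atoms: none
Why: Ullmann-type coupling as in step 15.

Step 20
Reactants: 31 nonamer aldehyde A–I
Product: 33 nonamer phenol A–I (hydroxyl on ring I C2), via nonamer formate 32 (not isolated)
Conditions: mCPBA, CH2Cl2, 0 °C to rt; then K2CO3 (cat.), MeOH, rt
Reagents that add atoms: 3-chloroperbenzoic acid, OOC(=O)c1cccc(Cl)c1
Why: Baeyer–Villiger oxidation and formate methanolysis as in step 14.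

Step 21
Reactants: 33 nonamer phenol A–I; 34 5-bromo-1,2,3-trimethoxybenzene
Product: 35 hexacosa-O-methyl ether of the target (protected decamer A–J)
Conditions: CuI (10 mol%), picolinic acid (20 mol%), K3PO4, DMSO, 90 °C
Reagents that add atoms: none
Why: Ullmann-type coupling of the crowded ring I phenol with an unhindered aryl bromide closes the chain with ring J.

Step 22
Reactants: 35 hexacosa-O-methyl ether of the target
Product: 36 CNP0255890.0 (free decamer with twenty-six hydroxyl groups)
Conditions: BBr3 (excess), CH2Cl2, −78 °C to rt; then degassed H2O, 0 °C, argon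
Reagents that add atoms: none
Why: Lewis-acid cleavage of aryl methyl ethers via aryloxyboranes and bromomethane; diaryl ether bonds are not attacked. Hydrolysis and isolation under argon protect the pyrogallol rings.

## Compound list

1 | syringaldehyde (4-hydroxy-3,5-dimethoxybenzaldehyde) | COc1cc(C=O)cc(OC)c1O | starting material
2 | 4-(benzyloxy)-3,5-dimethoxybenzaldehyde | COc1cc(C=O)cc(OC)c1OCc1ccccc1 | intermediate
3 | 4-(benzyloxy)-3,5-dimethoxyphenyl formate (not isolated) | COc1cc(OC=O)cc(OC)c1OCc1ccccc1 | intermediate
4 | 4-(benzyloxy)-3,5-dimethoxyphenol | COc1cc(O)cc(OC)c1OCc1ccccc1 | intermediate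
5 | methyl 4-chloro-3-oxobutanoate | COC(=O)CC(=O)CCl | starting material
6 | methyl 4-[4-(benzyloxy)-3,5-dimethoxyphenoxy]-3-oxobutanoate | COC(=O)CC(=O)COc1cc(OC)c(OCc2ccccc2)c(OC)c1 | intermediate
7 | methyl 4-[4-(benzyloxy)-3,5-dimethoxyphenoxy]-3-(trimethylsilyloxy)but-2-enoate (E/Z mixture, not isolated) | COC(=O)C=C(COc1cc(OC)c(OCc2ccccc2)c(OC)c1)O[Si](C)(C)C | intermediate
8 | 4-[4-(benzyloxy)-3,5-dimethoxyphenoxy]-1-methoxy-1,3-bis(trimethylsilyloxy)buta-1,3-diene (mixture of geometric isomers) | COC(O[Si](C)(C)C)=CC(O[Si](C)(C)C)=COc1cc(OC)c(OCc2ccccc2)c(OC)c1 | intermediate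
9 | methyl 3-chloro-3-oxopropanoate (methyl malonyl chloride) | COC(=O)CC(Cl)=O | starting material
10 | dimethyl 4-[4-(benzyloxy)-3,5-dimethoxyphenoxy]-3,5-dioxoheptanedioate | COC(=O)CC(=O)C(Oc1cc(OC)c(OCc2ccccc2)c(OC)c1)C(=O)CC(=O)OC | intermediate
11 | methyl 3-[4-(benzyloxy)-3,5-dimethoxyphenoxy]-2,4,6-trihydroxybenzoate | COC(=O)c1c(O)cc(O)c(Oc2cc(OC)c(OCc3ccccc3)c(OC)c2)c1O | intermediate
12 | 3-[4-(benzyloxy)-3,5-dimethoxyphenoxy]-2,4,6-trihydroxybenzoic acid (not isolated) | OC(=O)c1c(O)cc(O)c(Oc2cc(OC)c(OCc3ccccc3)c(OC)c2)c1O | intermediate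
13 | 2-[4-(benzyloxy)-3,5-dimethoxyphenoxy]benzene-1,3,5-triol | Oc1cc(O)c(Oc2cc(OC)c(OCc3ccccc3)c(OC)c2)c(O)c1 | intermediate
14 | 2-[4-(benzyloxy)-3,5-dimethoxyphenoxy]-1,3,5-trimethoxybenzene | COc1cc(OC)c(Oc2cc(OC)c(OCc3ccccc3)c(OC)c2)c(OC)c1 | intermediate
15 | 2,6-dimethoxy-4-(2,4,6-trimethoxyphenoxy)phenol (phenol A–B) | COc1cc(OC)c(Oc2cc(OC)c(O)c(OC)c2)c(OC)c1 | intermediate
16 | 3,4,5-trimethoxyaniline | COc1cc(N)cc(OC)c1OC | starting material
17 | 3,4,5-trimethoxybenzenediazonium tetrafluoroborate (not isolated) | COc1cc([N+]#N)cc(OC)c1OC.F[B-](F)(F)F | intermediate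
18 | 5-fluoro-1,2,3-trimethoxybenzene | COc1cc(F)cc(OC)c1OC | intermediate
19 | 6-fluoro-2,3,4-trimethoxybenzaldehyde | COc1cc(F)c(C=O)c(OC)c1OC | intermediate
20 | 4-bromo-2,6-dimethoxyphenol | COc1cc(Br)cc(OC)c1O | starting material
21 | 6-(4-bromo-2,6-dimethoxyphenoxy)-2,3,4-trimethoxybenzaldehyde | COc1cc(Oc2c(OC)cc(Br)cc2OC)c(C=O)c(OC)c1OC | intermediate
22 | 6-[2,6-dimethoxy-4-(2,4,6-trimethoxyphenoxy)phenoxy]-2,3,4-trimethoxybenzaldehyde (trimer aldehyde A–C) | COc1cc(OC)c(Oc2cc(OC)c(Oc3cc(OC)c(OC)c(OC)c3C=O)c(OC)c2)c(OC)c1 | intermediate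
23 | 6-[2,6-dimethoxy-4-(2,4,6-trimethoxyphenoxy)phenoxy]-2,3,4-trimethoxyphenyl formate (not isolated) | COc1cc(OC)c(Oc2cc(OC)c(Oc3cc(OC)c(OC)c(OC)c3OC=O)c(OC)c2)c(OC)c1 | intermediate
24 | 6-[2,6-dimethoxy-4-(2,4,6-trimethoxyphenoxy)phenoxy]-2,3,4-trimethoxyphenol (trimer phenol A–C) | COc1cc(OC)c(Oc2cc(OC)c(Oc3cc(OC)c(OC)c(OC)c3O)c(OC)c2)c(OC)c1 | intermediate
25 | pentamer aldehyde A–E: 24 O-arylated by the 4-(2-formyl-3,4,5-trimethoxyphenoxy)-3,5-dimethoxyphenyl group | COc1cc(OC)c(Oc2cc(OC)c(Oc3cc(OC)c(OC)c(OC)c3Oc3cc(OC)c(Oc4cc(OC)c(OC)c(OC)c4C=O)c(OC)c3)c(OC)c2)c(OC)c1 | intermediate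
26 | pentamer formate A–E: formate ester of 27 (not isolated) | COc1cc(OC)c(Oc2cc(OC)c(Oc3cc(OC)c(OC)c(OC)c3Oc3cc(OC)c(Oc4cc(OC)c(OC)c(OC)c4OC=O)c(OC)c3)c(OC)c2)c(OC)c1 | intermediate
27 | pentamer phenol A–E: hydroxyl on ring E C2 in place of the formyl group of 25 | COc1cc(OC)c(Oc2cc(OC)c(Oc3cc(OC)c(OC)c(OC)c3Oc3cc(OC)c(Oc4cc(OC)c(OC)c(OC)c4O)c(OC)c3)c(OC)c2)c(OC)c1 | intermediate
28 | heptamer aldehyde A–G: 27 O-arylated by the 4-(2-formyl-3,4,5-trimethoxyphenoxy)-3,5-dimethoxyphenyl group | COc1cc(OC)c(Oc2cc(OC)c(Oc3cc(OC)c(OC)c(OC)c3Oc3cc(OC)c(Oc4cc(OC)c(OC)c(OC)c4Oc4cc(OC)c(Oc5cc(OC)c(OC)c(OC)c5C=O)c(OC)c4)c(OC)c3)c(OC)c2)c(OC)c1 | intermediate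
29 | heptamer formate A–G: formate ester of 30 (not isolated) | COc1cc(OC)c(Oc2cc(OC)c(Oc3cc(OC)c(OC)c(OC)c3Oc3cc(OC)c(Oc4cc(OC)c(OC)c(OC)c4Oc4cc(OC)c(Oc5cc(OC)c(OC)c(OC)c5OC=O)c(OC)c4)c(OC)c3)c(OC)c2)c(OC)c1 | intermediate
30 | heptamer phenol A–G: hydroxyl on ring G C2 in place of the formyl group of 28 | COc1cc(OC)c(Oc2cc(OC)c(Oc3cc(OC)c(OC)c(OC)c3Oc3cc(OC)c(Oc4cc(OC)c(OC)c(OC)c4Oc4cc(OC)c(Oc5cc(OC)c(OC)c(OC)c5O)c(OC)c4)c(OC)c3)c(OC)c2)c(OC)c1 | intermediate
31 | nonamer aldehyde A–I: 30 O-arylated by the 4-(2-formyl-3,4,5-trimethoxyphenoxy)-3,5-dimethoxyphenyl group | COc1cc(OC)c(Oc2cc(OC)c(Oc3cc(OC)c(OC)c(OC)c3Oc3cc(OC)c(Oc4cc(OC)c(OC)c(OC)c4Oc4cc(OC)c(Oc5cc(OC)c(OC)c(OC)c5Oc5cc(OC)c(Oc6cc(OC)c(OC)c(OC)c6C=O)c(OC)c5)c(OC)c4)c(OC)c3)c(OC)c2)c(OC)c1 | intermediate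
32 | nonamer formate A–I: formate ester of 33 (not isolated) | COc1cc(OC)c(Oc2cc(OC)c(Oc3cc(OC)c(OC)c(OC)c3Oc3cc(OC)c(Oc4cc(OC)c(OC)c(OC)c4Oc4cc(OC)c(Oc5cc(OC)c(OC)c(OC)c5Oc5cc(OC)c(Oc6cc(OC)c(OC)c(OC)c6OC=O)c(OC)c5)c(OC)c4)c(OC)c3)c(OC)c2)c(OC)c1 | intermediate
33 | nonamer phenol A–I: hydroxyl on ring I C2 in place of the formyl group of 31 | COc1cc(OC)c(Oc2cc(OC)c(Oc3cc(OC)c(OC)c(OC)c3Oc3cc(OC)c(Oc4cc(OC)c(OC)c(OC)c4Oc4cc(OC)c(Oc5cc(OC)c(OC)c(OC)c5Oc5cc(OC)c(Oc6cc(OC)c(OC)c(OC)c6O)c(OC)c5)c(OC)c4)c(OC)c3)c(OC)c2)c(OC)c1 | intermediate
34 | 5-bromo-1,2,3-trimethoxybenzene | COc1cc(Br)cc(OC)c1OC | starting material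
35 | hexacosa-O-methyl ether of the target: 33 O-arylated by the 3,4,5-trimethoxyphenyl group | COc1cc(OC)c(Oc2cc(OC)c(Oc3cc(OC)c(OC)c(OC)c3Oc3cc(OC)c(Oc4cc(OC)c(OC)c(OC)c4Oc4cc(OC)c(Oc5cc(OC)c(OC)c(OC)c5Oc5cc(OC)c(Oc6cc(OC)c(OC)c(OC)c6Oc6cc(OC)c(OC)c(OC)c6)c(OC)c5)c(OC)c4)c(OC)c3)c(OC)c2)c(OC)c1 | intermediate
36 | CNP0255890.0: the decamer with all twenty-six hydroxyls free | Oc1cc(O)c(Oc2cc(O)c(Oc3cc(O)c(O)c(O)c3Oc3cc(O)c(Oc4cc(O)c(O)c(O)c4Oc4cc(O)c(Oc5cc(O)c(O)c(O)c5Oc5cc(O)c(Oc6cc(O)c(O)c(O)c6Oc6cc(O)c(O)c(O)c6)c(O)c5)c(O)c4)c(O)c3)c(O)c2)c(O)c1 | target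

## Step count and weak points

Total step count: 22. Longest linear sequence: 19 steps (steps 1–9, then 13–22). Steps 10–12 form the side branch that supplies 19 and 21.

**Step 6 (key step).** The cyclisation may be diverted to O-acylation (a 4-hydroxy-2-pyranone), or methoxide may cleave the 2-aryloxy-1,3-diketone by retro-Claisen attack before the C6 enolate forms; the aryloxy group at C4 weakens the diketone chelate that otherwise protects it. Fallback: ring A is not built but bought, and the A–B ether is made by coupling. The fallback sets out from 20. Benzylation of 20 with BnBr and K2CO3 in DMF would give 5-bromo-2-(benzyloxy)-1,3-dimethoxybenzene F1 as the ring B electrophile. Copper-catalysed coupling of F1 with purchased 2,4,6-trimethoxyphenol F2 under the conditions of step 15 would join the two rings, and the fallback returns to the route at 14.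

**Step 5.** Acylation may occur at C2 or at oxygen instead of at the aryloxy-bearing terminus, whose substituent slows attack. Traces of HCl may desilylate 8, and 10 may lactonise on work-up. Fallback: the aryloxy group is introduced after the triketide is built. The fallback sets out from 4 and 9. The parent diene 1-methoxy-1,3-bis(trimethylsilyloxy)buta-1,3-diene F3 would be acylated with 9 to give dimethyl 3,5-dioxoheptanedioate F4 after aqueous work-up. Diazo transfer to F4 with 4-acetamidobenzenesulfonyl azide and Et3N at the central methylene would give dimethyl 4-diazo-3,5-dioxoheptanedioate F5 as the carbene precursor. O–H insertion of the carbenoid from F5 into phenol 4, catalysed by Rh2(OAc)4, returns at 10. This detour has its own exposure in the site selectivity of the diazo transfer.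

**Step 13 (and step 12).** The displacement may stall, because the formyl group of 19 is itself fed by ortho and para methoxy donors and activates the fluoride only moderately, and the phenoxide is crowded. Forcing temperatures invite aldehyde decomposition. Fallback: copper catalysis instead of SNAr. The fallback sets out from 15 and 34. Rieche formylation of 34 would give 6-bromo-2,3,4-trimethoxybenzaldehyde F6 in one step. The ortho-formyl bromide of F6 would couple with 15 under the conditions of step 15, and the fallback returns at 22.

**Step 15 (the same applies to steps 17, 19 and 21).** Coupling of two electron-rich, crowded partners may be slow, with reductive loss of bromine from 21 and catalyst deactivation by the many ether oxygens; the problem should grow with chain length. Fallback: the two rings are added one at a time without metal. The fallback sets out from 24. SNAr of 24 with purchasable 4-fluoro-2,6-dimethoxybenzaldehyde F7 in DMF with K2CO3 would give tetramer aldehyde A–D F8 with the formyl group para to the new ether oxygen. Baeyer–Villiger oxidation of F8 as in step 14 would pass through tetramer formate A–D F9 and give, after methanolysis, tetramer phenol A–D F10 with its hydroxyl between two methoxy groups. SNAr of F10 with 19 as in step 13 returns at 25.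

**Step 22.** Cleavage of twenty-six methyl ethers may stop short and give partially methylated mixtures, and the free polyphenol may oxidise during aqueous work-up and chromatography. Fallback: isolation through a stable derivative. The fallback sets out from 35. The crude demethylation product would be acetylated with Ac2O and pyridine to the decamer hexacosaacetate F11 and purified in that form on silica. Deacetylation of F11 with NaOMe in degassed MeOH, followed by acidification, returns at 36.

## Further compounds

F1 | step 6 | 5-bromo-2-(benzyloxy)-1,3-dimethoxybenzene | COc1cc(Br)cc(OC)c1OCc1ccccc1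
F2 | step 6 | 2,4,6-trimethoxyphenol (purchased) | COc1cc(OC)c(O)c(OC)c1
F3 | step 5 | 1-methoxy-1,3-bis(trimethylsilyloxy)buta-1,3-diene | COC(O[Si](C)(C)C)=CC(=C)O[Si](C)(C)C
F4 | step 5 | dimethyl 3,5-dioxoheptanedioate | COC(=O)CC(=O)CC(=O)CC(=O)OC
F5 | step 5 | dimethyl 4-diazo-3,5-dioxoheptanedioate | COC(=O)CC(=O)C(=[N+]=[N-])C(=O)CC(=O)OC
F6 | step 13 | 6-bromo-2,3,4-trimethoxybenzaldehyde | COc1cc(Br)c(C=O)c(OC)c1OC
F7 | step 15 | 4-fluoro-2,6-dimethoxybenzaldehyde (purchased) | COc1cc(F)cc(OC)c1C=O
F8 | step 15 | tetramer aldehyde A–D: 24 O-arylated by the 4-formyl-3,5-dimethoxyphenyl group | COc1cc(OC)c(Oc2cc(OC)c(Oc3cc(OC)c(OC)c(OC)c3Oc3cc(OC)c(C=O)c(OC)c3)c(OC)c2)c(OC)c1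
F9 | step 15 | tetramer formate A–D: formate ester of the tetramer phenol (not isolated) | COc1cc(OC)c(Oc2cc(OC)c(Oc3cc(OC)c(OC)c(OC)c3Oc3cc(OC)c(OC=O)c(OC)c3)c(OC)c2)c(OC)c1
F10 | step 15 | tetramer phenol A–D: hydroxyl on ring D in place of the formyl group of the tetramer aldehyde | COc1cc(OC)c(Oc2cc(OC)c(Oc3cc(OC)c(OC)c(OC)c3Oc3cc(OC)c(O)c(OC)c3)c(OC)c2)c(OC)c1
F11 | step 22 | decamer hexacosaacetate (all twenty-six hydroxyls of 36 acetylated) | CC(=O)Oc1cc(OC(C)=O)c(Oc2cc(OC(C)=O)c(Oc3cc(OC(C)=O)c(OC(C)=O)c(OC(C)=O)c3Oc3cc(OC(C)=O)c(Oc4cc(OC(C)=O)c(OC(C)=O)c(OC(C)=O)c4Oc4cc(OC(C)=O)c(Oc5cc(OC(C)=O)c(OC(C)=O)c(OC(C)=O)c5Oc5cc(OC(C)=O)c(Oc6cc(OC(C)=O)c(OC(C)=O)c(OC(C)=O)c6Oc6cc(OC(C)=O)c(OC(C)=O)c(OC(C)=O)c6)c(OC(C)=O)c5)c(OC(C)=O)c4)c(OC(C)=O)c3)c(OC(C)=O)c2)c(OC(C)=O)c1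
A1 | alternative 1 | octa-O-methyl ether of the target with eighteen free hydroxyls | COc1cc(O)c(Oc2cc(O)c(Oc3cc(O)c(OC)c(O)c3Oc3cc(O)c(Oc4cc(O)c(OC)c(O)c4Oc4cc(O)c(Oc5cc(O)c(OC)c(O)c5Oc5cc(O)c(Oc6cc(O)c(OC)c(O)c6Oc6cc(OC)c(OC)c(OC)c6)c(O)c5)c(O)c4)c(O)c3)c(O)c2)c(O)c1
A2 | alternative 1 | octadecaformyl decamer (formyl in place of each free hydroxyl of A1) | COc1cc(C=O)c(Oc2cc(C=O)c(Oc3cc(C=O)c(OC)c(C=O)c3Oc3cc(C=O)c(Oc4cc(C=O)c(OC)c(C=O)c4Oc4cc(C=O)c(Oc5cc(C=O)c(OC)c(C=O)c5Oc5cc(C=O)c(Oc6cc(C=O)c(OC)c(C=O)c6Oc6cc(OC)c(OC)c(OC)c6)c(C=O)c5)c(C=O)c4)c(C=O)c3)c(C=O)c2)c(C=O)c1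
A3 | alternative 2 | 2-(2-bromo-3,4,5-trimethoxyphenoxy)-3-ethoxy-5-(triisopropylsilyloxy)phenol | CCOc1cc(O[Si](C(C)C)(C(C)C)C(C)C)cc(O)c1Oc2cc(OC)c(OC)c(OC)c2Br
A4 | alternative 2 | 4-(2-bromo-3,4,5-trimethoxyphenoxy)-3-ethoxycyclobut-2-en-1-one (racemic) | CCOC1=CC(=O)C1Oc1cc(OC)c(OC)c(OC)c1Br
A5 | alternative 2 | (triisopropylsilyloxy)acetylene | C#CO[Si](C(C)C)(C(C)C)C(C)C
A6 | alternative 3 | trimer phenol A–C with ring C C2 hydroxyl free (identical with 24) | Oc1c(OC)c(OC)c(OC)cc1Oc2c(OC)cc(Oc3c(OC)cc(OC)cc3OC)cc2OC
A7 | alternative 3 | 2,3,4-trimethoxy-4-[(Z)-2-[2,6-dimethoxy-4-(2,4,6-trimethoxyphenoxy)phenoxy]ethenyl]cyclobut-2-en-1-one (racemic) | COC1=C(OC)C(OC)(/C=C\Oc2c(OC)cc(Oc3c(OC)cc(OC)cc3OC)cc2OC)C1=O
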